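**Plan**

- Feature: ring A (C1 ester carbonyl, C2 2-oxononyl chain, C4 OMe, C6 OH) is a 6-alkyl-4-methoxysalicylate. Its C3–C6 unit with oxygen on C4 and C6 is an acetoacetate-type diene, and its C1–C2 unit is an alk-2-ynoate.
- Cuts: first the benzyl ester of ring B and the dioxolane on the side-chain ketone, then ring A across C1–C6 and C2–C3, then the ester C–O bond to O4 of ring B, then the alkyne–CO2H bond and the alkyne itself.
- Forward: the ketal-protected alkyne chain is built from ethyl 3-oxodecanoate and carboxylated. The unhindered ynoic acid is esterified with benzyl orsellinate (ring B is bought as orsellinic acid). Ring A, the only ring made, is then annulated onto that ester, and two deprotections finish the route.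
- Stereochemistry: the target has no stereocentre and no stereogenic double bond, so nothing has to be set.

Key step: step 8

Remark on the chemistry: the geometry of the silyl ketene acetal double bond of the diene is immaterial, because that carbon ends as the sp2 carbon C6 of ring A; the diene is drawn as the E isomer. Ring B is the orsellinate ring and O4 is its esterified oxygen.

**Route**

Step 1
Reactants: 1 ethyl 3-oxodecanoate
Product: 2 ethyl 2-(2-heptyl-1,3-dioxolan-2-yl)acetate
Conditions: HOCH2CH2OH (3 equiv), p-TsOH·H2O (cat.), toluene, reflux, Dean–Stark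
Reagents that add atoms: ethylene glycol, OCCO
Why: Acid-catalysed ketalisation driven by azeotropic removal of water; of the two carbonyl groups only the ketone is electrophilic enough to form the dioxolane, so the ester stays available for the next step.

Step 2
Reactants: 2 ethyl 2-(2-heptyl-1,3-dioxolan-2-yl)acetate
Product: 3 2-(2-heptyl-1,3-dioxolan-2-yl)acetaldehyde
Conditions: i-Bu2AlH (1.1 equiv), CH2Cl2, −78 °C; MeOH, then aq. KNaC4H4O6
Reagents that add atoms: none
Why: Partial reduction of an ester with i-Bu2AlH: the tetrahedral aluminium hemiacetal, stabilised at −78 °C by chelation to a dioxolane oxygen, should collapse to the aldehyde only on the aqueous quench, when no hydride is left.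

Step 3
Reactants: 3 2-(2-heptyl-1,3-dioxolan-2-yl)acetaldehyde
Product: 4 2-heptyl-2-(prop-2-yn-1-yl)-1,3-dioxolane
Conditions: dimethyl (1-diazo-2-oxopropyl)phosphonate (1.3 equiv), K2CO3 (2 equiv), MeOH, 0 °C → rt
Reagents that add atoms: dimethyl (1-diazo-2-oxopropyl)phosphonate, COP(=O)(OC)C(=[N+]=[N-])C(C)=O
Why: Seyferth–Gilbert homologation in its Ohira–Bestmann form: methanolysis of the acetyl group frees the diazomethylphosphonate anion, which olefinates the aldehyde to a diazoalkene that loses N2 and rearranges by 1,2-hydrogen shift to the terminal alkyne under conditions the ketal tolerates.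

Step 4
Reactants: 4 2-heptyl-2-(prop-2-yn-1-yl)-1,3-dioxolane
Product: 6 4-(2-heptyl-1,3-dioxolan-2-yl)but-2-ynoic acid, via lithium acetylide 5 (not isolated)
Conditions: n-BuLi (1.05 equiv), THF, −78 °C; CO2 (g), −78 → 0 °C; cold 0.5 M HCl to pH 3, rapid extraction
Reagents that add atoms: carbon dioxide, O=C=O
Why: Deprotonation of the terminal alkyne, which is far more acidic than the propargylic CH2, followed by carboxylation of the lithium acetylide is the standard entry to alk-2-ynoic acids, and the brief cold acidification should spare the dioxolane.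

Step 5
Reactants: 7 orsellinic acid (2,4-dihydroxy-6-methylbenzoic acid)
Product: 8 benzyl 2,4-dihydroxy-6-methylbenzoate (benzyl orsellinate)
Conditions: BnBr (1.05 equiv), KHCO3 (1.1 equiv), DMF, rt
Reagents that add atoms: benzyl bromide, BrCc1ccccc1
Why: Chemoselective SN2 O-alkylation of the carboxylate: KHCO3 deprotonates only the carboxylic acid, so both phenols stay free and the hydrogenolysable ester is installed in one step without heating the decarboxylation-prone acid.

Step 6
Reactants: 6 4-(2-heptyl-1,3-dioxolan-2-yl)but-2-ynoic acid; 8 benzyl 2,4-dihydroxy-6-methylbenzoate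
Product: 9 benzyl 4-{[4-(2-heptyl-1,3-dioxolan-2-yl)but-2-ynoyl]oxy}-2-hydroxy-6-methylbenzoate
Conditions: DCC (1.1 equiv), DMAP (5 mol %), CH2Cl2, −20 → 0 °C
Reagents that add atoms: none
Why: Steglich esterification: the unhindered ynoic acid, activated as its O-acylisourea, should acylate the 4-OH of ring B because the 2-OH is held in a hydrogen bond to the benzyl ester carbonyl, the usual site selectivity of orsellinate esters, while low temperature and little DMAP limit conjugate addition to the ynoate.

Step 7
Reactants: 10 methyl (E)-3-methoxybut-2-enoate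
Product: 12 (1E)-1,3-dimethoxy-1-[(trimethylsilyl)oxy]buta-1,3-diene, via lithium dienolate 11 (not isolated)
Conditions: LiN(i-Pr)2 (commercial solution, 1.1 equiv), THF, −78 °C; Me3SiCl (1.2 equiv), −78 °C → rt; pentane, filtration under argon, bulb-to-bulb distillation
Reagents that add atoms: chlorotrimethylsilane, C[Si](C)(C)Cl
Why: γ-Deprotonation of the vinylogous carbonate ester gives the extended lithium dienolate, whose kinetic O-silylation with Me3SiCl gives the Brassard-type silyl ketene acetal diene.

Step 8
Reactants: 9 benzyl 4-{[4-(2-heptyl-1,3-dioxolan-2-yl)but-2-ynoyl]oxy}-2-hydroxy-6-methylbenzoate; 12 (1E)-1,3-dimethoxy-1-[(trimethylsilyl)oxy]buta-1,3-diene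
Product: 15 benzyl 4-({2-[(2-heptyl-1,3-dioxolan-2-yl)methyl]-6-hydroxy-4-methoxybenzoyl}oxy)-2-hydroxy-6-methylbenzoate, via ring B trimethylsilyl ether 13 (not isolated), via cyclohexa-1,4-diene cycloadduct 14 (not isolated)
Conditions: 12 (3.5 equiv), toluene, 23 °C, 1 h, then 120 °C, sealed tube, argon; then 0.1 M HCl, THF, 0 °C
Reagents that add atoms: none
Why: One equivalent of the silyl ketene acetal first transfers its trimethylsilyl group to the chelated ring B phenol (13), which keeps that phenol from adding to the alkyne; a second equivalent then adds to the ynoate in a strongly asynchronous normal-electron-demand (4+2) cycloaddition, the diene CH2 terminus bonding to the ynoate β-carbon (ring A C3–C2) ahead of the ketene acetal carbon bonding to the α-carbon (C6–C1). The closest known reaction type is the Diels–Alder benzannulation of 1-alkoxy-1-silyloxy-3-alkoxybutadienes with alkynoates to give salicylates, applied here to an aryl ester, whose weaker oxygen donation should make the ynoate more electrophilic than an alkyl ynoate. Ring A is closed by the intermolecular cycloaddition itself as the cyclohexa-1,4-diene 14; cold dilute acid then hydrolyses the mixed methyl silyl ketal at C6 to a dienone that tautomerises to the phenol and also frees the ring B phenol, so C6 ends as OH and C4 as OMe with no selective methylation. No stereocentre results, since the one sp3 centre formed (C6 of 14, racemic) is erased on aromatisation. The step needs regioselectivity, which the push–pull polarisation secures (largest HOMO coefficient at the diene CH2, largest LUMO coefficient at the ynoate β-carbon), placing the ester next to the new phenol. It also needs the alkyne to react in preference to the two ester carbonyls, which the absence of Lewis acid and free nucleophile secures, together with the ketone being masked as a dioxolane that cannot enol-lactonise onto the aryl ester.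

Step 9
Reactants: 15 benzyl 4-({2-[(2-heptyl-1,3-dioxolan-2-yl)methyl]-6-hydroxy-4-methoxybenzoyl}oxy)-2-hydroxy-6-methylbenzoate
Product: 16 benzyl 2-hydroxy-4-{[2-hydroxy-4-methoxy-6-(2-oxononyl)benzoyl]oxy}-6-methylbenzoate
Conditions: 1 M HCl, THF, 23 °C
Reagents that add atoms: water, O
Why: Acid-catalysed hydrolysis of the dioxolane (ketal cleavage) should proceed in dilute aqueous acid at room temperature, where the benzyl ester and the aryl ester are stable and the freed ketone is not driven to enol-lactonise onto the depside carbonyl.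

Step 10
Reactants: 16 benzyl 2-hydroxy-4-{[2-hydroxy-4-methoxy-6-(2-oxononyl)benzoyl]oxy}-6-methylbenzoate
Product: 17 2-hydroxy-4-{[2-hydroxy-4-methoxy-6-(2-oxononyl)benzoyl]oxy}-6-methylbenzoic acid (CNP0320117.0)
Conditions: H2 (1 atm), 10% Pd/C, EtOAc, 23 °C; filtration, evaporation below 30 °C
Reagents that add atoms: none
Why: Hydrogenolysis of a benzyl ester over palladium on carbon is the standard final step of depside syntheses; the aryl ester, the aryl methyl ether and the non-benzylic dialkyl ketone should be inert under one atmosphere of hydrogen, and toluene is the only by-product.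

**Compound list**

1 | ethyl 3-oxodecanoate | CCCCCCCC(=O)CC(=O)OCC | starting material
2 | ethyl 2-(2-heptyl-1,3-dioxolan-2-yl)acetate | CCCCCCCC1(CC(=O)OCC)OCCO1 | intermediate
3 | 2-(2-heptyl-1,3-dioxolan-2-yl)acetaldehyde | CCCCCCCC1(CC=O)OCCO1 | intermediate
4 | 2-heptyl-2-(prop-2-yn-1-yl)-1,3-dioxolane | CCCCCCCC1(CC#C)OCCO1 | intermediate
5 | lithium acetylide of 4, [3-(2-heptyl-1,3-dioxolan-2-yl)prop-1-yn-1-yl]lithium (not isolated) | CCCCCCCC1(CC#C[Li])OCCO1 | intermediate
6 | 4-(2-heptyl-1,3-dioxolan-2-yl)but-2-ynoic acid | CCCCCCCC1(CC#CC(=O)O)OCCO1 | intermediate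
7 | orsellinic acid (2,4-dihydroxy-6-methylbenzoic acid) | Cc1cc(O)cc(O)c1C(=O)O | starting material
8 | benzyl 2,4-dihydroxy-6-methylbenzoate | Cc1cc(O)cc(O)c1C(=O)OCc1ccccc1 | intermediate
9 | benzyl 4-{[4-(2-heptyl-1,3-dioxolan-2-yl)but-2-ynoyl]oxy}-2-hydroxy-6-methylbenzoate | CCCCCCCC1(CC#CC(=O)Oc2cc(C)c(C(=O)OCc3ccccc3)c(O)c2)OCCO1 | intermediate
10 | methyl (E)-3-methoxybut-2-enoate | CO/C(C)=C/C(=O)OC | starting material
11 | lithium (1Z)-1,3-dimethoxybuta-1,3-dien-1-olate (not isolated) | COC(=C)/C=C(\OC)O[Li] | intermediate
12 | (1E)-1,3-dimethoxy-1-[(trimethylsilyl)oxy]buta-1,3-diene | COC(=C)/C=C(\OC)O[Si](C)(C)C | intermediate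
13 | benzyl 4-{[4-(2-heptyl-1,3-dioxolan-2-yl)but-2-ynoyl]oxy}-6-methyl-2-[(trimethylsilyl)oxy]benzoate (not isolated) | CCCCCCCC1(CC#CC(=O)Oc2cc(C)c(C(=O)OCc3ccccc3)c(O[Si](C)(C)C)c2)OCCO1 | intermediate
14 | benzyl 4-({2-[(2-heptyl-1,3-dioxolan-2-yl)methyl]-4,6-dimethoxy-6-[(trimethylsilyl)oxy]cyclohexa-1,4-diene-1-carbonyl}oxy)-6-methyl-2-[(trimethylsilyl)oxy]benzoate, racemic at C6 (not isolated) | COC1=CC(OC)(O[Si](C)(C)C)C(C(=O)Oc2cc(C)c(C(=O)OCc3ccccc3)c(O[Si](C)(C)C)c2)=C(CC2(CCCCCCC)OCCO2)C1 | intermediate
15 | benzyl 4-({2-[(2-heptyl-1,3-dioxolan-2-yl)methyl]-6-hydroxy-4-methoxybenzoyl}oxy)-2-hydroxy-6-methylbenzoate | CCCCCCCC1(Cc2cc(OC)cc(O)c2C(=O)Oc2cc(C)c(C(=O)OCc3ccccc3)c(O)c2)OCCO1 | intermediate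
16 | benzyl 2-hydroxy-4-{[2-hydroxy-4-methoxy-6-(2-oxononyl)benzoyl]oxy}-6-methylbenzoate | CCCCCCCC(=O)Cc1cc(OC)cc(O)c1C(=O)Oc1cc(C)c(C(=O)OCc2ccccc2)c(O)c1 | intermediate
17 | 2-hydroxy-4-{[2-hydroxy-4-methoxy-6-(2-oxononyl)benzoyl]oxy}-6-methylbenzoic acid | CCCCCCCC(=O)Cc1cc(OC)cc(O)c1C(=O)Oc1cc(C)c(C(=O)O)c(O)c1 | target

**Count**

Total steps: 10. Longest linear sequence: 8 steps (steps 1, 2, 3, 4, 6, 8, 9, 10); steps 5 and 7 supply ring B and the diene.

**Steps most likely to fail**

Step 8. The cycloaddition at the β-branched ynoate carbon may be slow enough that the methoxy diene is lost first by silyl transfer, hydrolysis and oligomerisation. Long heating could also let the ynoate drift to the allenoate. The fallback sets out from 9 and uses purchased 1-methoxy-1,3-bis(trimethylsilyloxy)buta-1,3-diene, a shelf-stable diene that can be used neat in large excess at 130–140 °C and belongs to the class with the longest record of thermal additions to β-alkyl ynoate esters. Silylation to 13 and cycloaddition should give benzyl 4-({2-[(2-heptyl-1,3-dioxolan-2-yl)methyl]-6-methoxy-4,6-bis[(trimethylsilyl)oxy]cyclohexa-1,4-diene-1-carbonyl}oxy)-6-methyl-2-[(trimethylsilyl)oxy]benzoate F1, which is not isolated. Cold dilute acid should convert it to benzyl 4-({2-[(2-heptyl-1,3-dioxolan-2-yl)methyl]-4,6-dihydroxybenzoyl}oxy)-2-hydroxy-6-methylbenzoate F2. A Mitsunobu methylation (MeOH, PPh3, DIAD, THF, 0 °C) should then etherify only the ring A 4-OH, the one phenol not locked in a hydrogen bond to an ester carbonyl, and the route is rejoined at 15.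

Step 6. Rearrangement of the O-acylisourea to the N-acylurea, or conjugate addition of DMAP or of the phenol to the activated ynoate, may outrun acyl transfer to the 4-OH. The fallback sets out from 6 and separates activation from acylation. 1-Chloro-N,N,2-trimethylprop-1-en-1-amine in CH2Cl2 at 0 °C should give, under neutral conditions that spare the dioxolane, 4-(2-heptyl-1,3-dioxolan-2-yl)but-2-ynoyl chloride F3. Adding this to 8 and 2,6-lutidine in CH2Cl2 at −40 °C, with no carbodiimide or nucleophilic catalyst present, returns to the route at 9.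

Step 3. In K2CO3/MeOH the β-ketal aldehyde may undergo base-induced β-elimination, opening the dioxolane to an enol ether enal, or aldol self-condensation before it is olefinated. The fallback sets out from 3 and uses the non-basic dibromomethylene ylide of the Corey–Fuchs reaction (CBr4, PPh3, Et3N, CH2Cl2, 0 °C) to give 2-(3,3-dibromoprop-2-en-1-yl)-2-heptyl-1,3-dioxolane F4. n-BuLi (2.1 equiv, THF, −78 °C) should convert F4 by bromine–lithium exchange and rearrangement directly into the lithium acetylide 5, which is carboxylated in the same flask as in step 4. The route is rejoined at 6, and alkyne 4 need not be isolated.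

**Further compounds**

F1 | step 8 | benzyl 4-({2-[(2-heptyl-1,3-dioxolan-2-yl)methyl]-6-methoxy-4,6-bis[(trimethylsilyl)oxy]cyclohexa-1,4-diene-1-carbonyl}oxy)-6-methyl-2-[(trimethylsilyl)oxy]benzoate | COC1(O[Si](C)(C)C)C=C(O[Si](C)(C)C)CC(CC2(CCCCCCC)OCCO2)=C1C(=O)Oc1cc(C)c(C(=O)OCc2ccccc2)c(O[Si](C)(C)C)c1
F2 | step 8 | benzyl 4-({2-[(2-heptyl-1,3-dioxolan-2-yl)methyl]-4,6-dihydroxybenzoyl}oxy)-2-hydroxy-6-methylbenzoate | CCCCCCCC1(Cc2cc(O)cc(O)c2C(=O)Oc2cc(C)c(C(=O)OCc3ccccc3)c(O)c2)OCCO1
F3 | step 6 | 4-(2-heptyl-1,3-dioxolan-2-yl)but-2-ynoyl chloride | CCCCCCCC1(CC#CC(=O)Cl)OCCO1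
F4 | step 3 | 2-(3,3-dibromoprop-2-en-1-yl)-2-heptyl-1,3-dioxolane | CCCCCCCC1(CC=C(Br)Br)OCCO1
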